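**Retrosynthetic overview**
1. Target 22 ⇐ keto acid 20 by late α-methylation at C6; 20 ⇐ aldehyde 17 by CHO → CO2H and C5–OSiEt3 → C=O.
2. 17 ⇐ open-chain pentaenal 13 by an amine-catalysed asymmetric intramolecular Diels–Alder reaction (IMDA; bonds C3–C7 and C2–C10). Cyclopentane ring A and cyclohexene ring B form together in this one step.
3. 13 ⇐ tetraenal 10 + silyl dienol ether 12 by a vinylogous Mukaiyama aldol reaction (bond C4–C5).
4. 10 ⇐ but-3-en-1-ol by cross-metathesis, two Wittig and one Horner–Wadsworth–Emmons olefination, then oxidation; 12 ⇐ 2-ethylhex-2-enal.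

Assumption: chain locants C1–C14 (C1 = CO2H carbon, C5 = ring carbonyl carbon, C14 = PhCH) are used for every compound, and the cinchona amine that leads to the drawn enantiomer is assigned from the sense shown by the first run.

**Step 1**
Reactants: 1 but-3-en-1-ol; 2 methacrolein (2-methylprop-2-enal)
Product: 3 (2E)-5-hydroxy-2-methylpent-2-enal
Conditions: 2 (5 equiv), second-generation Grubbs catalyst RuCl2(=CHPh)(PCy3)(H2IMes) (3 mol %), CH2Cl2, 40 °C
Reagents that add atoms: none
Why: Olefin cross-metathesis of a terminal alkene with the electron-poor 1,1-disubstituted partner gives the thermodynamic (E)-trisubstituted enal and tolerates the free alcohol.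

**Step 2**
Reactants: 3 (2E)-5-hydroxy-2-methylpent-2-enal; 4 2-(triphenylphosphoranylidene)propanal
Product: 5 (2E,4E)-7-hydroxy-2,4-dimethylhepta-2,4-dienal
Conditions: 4 (1.05 equiv), toluene, 90 °C
Reagents that add atoms: none
Why: Wittig olefination with a stabilised formyl ylide is (E)-selective, and the more conjugated dienal product reacts more slowly than 3, so one homologation dominates.

**Step 3**
Reactants: 5 (2E,4E)-7-hydroxy-2,4-dimethylhepta-2,4-dienal; 6 2-(triphenylphosphoranylidene)butanal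
Product: 7 (2E,4E,6E)-2-ethyl-9-hydroxy-4,6-dimethylnona-2,4,6-trienal
Conditions: 6 (1.1 equiv), toluene, 100 °C
Reagents that add atoms: none
Why: A second (E)-selective Wittig olefination with the ethyl-branched stabilised ylide installs C12 (with its ethyl group) and C13.

**Step 4**
Reactants: 7 (2E,4E,6E)-2-ethyl-9-hydroxy-4,6-dimethylnona-2,4,6-trienal; 8 diethyl benzylphosphonate
Product: 9 (3E,5E,7E,9E)-8-ethyl-4,6-dimethyl-10-phenyldeca-3,5,7,9-tetraen-1-ol
Conditions: 8 (1.3 equiv), potassium tert-butoxide (2.5 equiv), THF, 0 °C → rt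
Reagents that add atoms: none
Why: Horner–Wadsworth–Emmons olefination with the benzylphosphonate anion gives the (E)-styryl terminus, the alkoxide being a spectator.

**Step 5**
Reactants: 9 (3E,5E,7E,9E)-8-ethyl-4,6-dimethyl-10-phenyldeca-3,5,7,9-tetraen-1-ol
Product: 10 (3E,5E,7E,9E)-8-ethyl-4,6-dimethyl-10-phenyldeca-3,5,7,9-tetraenal
Conditions: Dess–Martin periodinane (1.2 equiv), NaHCO3, CH2Cl2, 0 °C, 30 min; crude 10 used at once
Reagents that add atoms: none
Why: Buffered Dess–Martin oxidation is non-enolising, so the β,γ-unsaturated aldehyde is obtained without migration of the double bond into conjugation.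

**Step 6**
Reactants: 11 (2E)-2-ethylhex-2-enal
Product: 12 triethyl{[(1E,3E)-2-ethylhexa-1,3-dien-1-yl]oxy}silane
Conditions: Et3SiOTf (1.2 equiv), Et3N (1.5 equiv), Et2O, 0 °C → rt
Reagents that add atoms: triethylsilyl trifluoromethanesulfonate, CC[Si](CC)(CC)OS(=O)(=O)C(F)(F)F
Why: Soft enolisation (O-silylation, then γ-deprotonation of the s-trans enal) gives the (1E,3E)-silyl dienol ether.

**Step 7**
Reactants: 10 (3E,5E,7E,9E)-8-ethyl-4,6-dimethyl-10-phenyldeca-3,5,7,9-tetraenal; 12 triethyl{[(1E,3E)-2-ethylhexa-1,3-dien-1-yl]oxy}silane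
Product: 13 (2E,7E,9E,11E,13E)-2,4,12-triethyl-8,10-dimethyl-14-phenyl-5-[(triethylsilyl)oxy]tetradeca-2,7,9,11,13-pentaenal (all four C4/C5 stereoisomers)
Conditions: 12 (1.5 equiv), B(C6F5)3 (10 mol %), CH2Cl2/Et2O 9:1, −78 °C
Reagents that add atoms: none
Why: Vinylogous Mukaiyama aldol reaction in which the bulky borane activates the aldehyde, 12 attacks through its γ-carbon (C4) and silyl transfer to the aldolate releases the borane and delivers the silyl ether directly; C4 and C5 form unselectively, which is harmless because C4 is equilibrated in step 8 and C5 becomes the ketone in step 10.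

**Step 8**
Reactants: 13 (2E,7E,9E,11E,13E)-2,4,12-triethyl-8,10-dimethyl-14-phenyl-5-[(triethylsilyl)oxy]tetradeca-2,7,9,11,13-pentaenal
Product: 17 3,4-diethyl-5-[(1E,3E)-2-ethyl-4-phenylbuta-1,3-dien-1-yl]-5,7-dimethyl-2-[(triethylsilyl)oxy]-2,3,3a,4,5,7a-hexahydro-1H-indene-4-carbaldehyde (trans-fused; C2, C3, C4, C7, C10 of the chain as in 22; both C5 epimers), via iminium ion 14 (not isolated), via dienamine 15 (not isolated), via cycloadduct iminium ion 16 (not isolated)
Conditions: 9-amino(9-deoxy)epi-quinidine or 9-amino(9-deoxy)epi-quinine (20 mol %, the pseudo-enantiomer that furnishes the drawn configuration), CF3CO2H (40 mol %), toluene (0.05 M), 25 °C, 72 h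
Reagents that add atoms: none
Why: Proposed new method: a primary-amine-catalysed dynamic kinetic asymmetric IMDA, in which condensation of the cinchona amine with the α-branched enal gives iminium ion 14 (LUMO lowered, one face shielded), reversible γ-deprotonation to dienamine 15 interconverts the two C4 epimers faster than cyclisation, and A1,3 strain between the C2 ethyl group and C4 lets only the epimer whose tether lies on the open face cyclise through the endo (iminium under the diene) transition state, so that the C3–C7 and C2–C10 bonds form with C2, C3, C7 and C10 set by the catalyst, C4 set by the substrate (ethyl trans to C2) and the unselective C5 centre carried as a spectator; the closest known reactions are amine-catalysed enantioselective IMDA reactions of trienals through iminium ions, cinchona primary amine activation of α-branched enals and their γ-epimerisation through dienamines, none yet combined or shown for an α,γ-branched enal that closes two adjacent quaternary centres.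

**Step 9**
Reactants: 17 (the silyloxy aldehyde, both C5 epimers)
Product: 18 3,4-diethyl-5-[(1E,3E)-2-ethyl-4-phenylbuta-1,3-dien-1-yl]-5,7-dimethyl-2-[(triethylsilyl)oxy]-2,3,3a,4,5,7a-hexahydro-1H-indene-4-carboxylic acid (both C5 epimers)
Conditions: NaClO2, NaH2PO4, 2-methyl-2-butene (40 equiv), t-BuOH/H2O, 0 °C → rt
Reagents that add atoms: sodium chlorite, [Na+].[O-]Cl=O
Why: Pinnick oxidation is selective for the aldehyde (which has no α-hydrogen to epimerise), and the large excess of scavenger keeps hypochlorous acid away from the styryl diene.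

**Step 10**
Reactants: 18 (the silyloxy acid, both C5 epimers)
Product: 20 (3S,3aR,4R,5R,7aS)-3,4-diethyl-5-[(1E,3E)-2-ethyl-4-phenylbuta-1,3-dien-1-yl]-5,7-dimethyl-2-oxo-2,3,3a,4,5,7a-hexahydro-1H-indene-4-carboxylic acid, via hydroxy acid 19 (not isolated)
Conditions: IBX (3 equiv), DMSO, 25 → 40 °C
Reagents that add atoms: none
Why: IBX in DMSO cleaves the secondary triethylsilyl ether and oxidises the freed alcohol to the ketone in one operation, which merges the two C5 epimers; C4, now α to the ketone, already sits trans to C2 and can only equilibrate to that same, more stable, configuration.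

**Step 11**
Reactants: 20 (the keto acid)
Product: 22 (1S,3S,3aR,4R,5R,7aR)-3,4-diethyl-5-[(1E,3E)-2-ethyl-4-phenylbuta-1,3-dien-1-yl]-1,5,7-trimethyl-2-oxo-2,3,3a,4,5,7a-hexahydro-1H-indene-4-carboxylic acid (CNP0268209.1), via dilithium enolate carboxylate 21 (not isolated)
Conditions: lithium diisopropylamide (2.3 equiv), THF/DMPU, −78 °C; MeI (1.5 equiv), −78 → −40 °C; aq HCl work-up
Reagents that add atoms: iodomethane, CI
Why: Kinetic enolate alkylation, in which the base removes the carboxyl proton and then a proton from the less hindered C6 methylene (C4 is tertiary and flanked by the quaternary C2), and iodomethane attacks the cyclopentanone enolate trans to the C7–C8 bond, giving the C6 methyl cis to H7, which is also the thermodynamic arrangement.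

**Compound list**
1 | but-3-en-1-ol | C=CCCO | starting material
2 | methacrolein (2-methylprop-2-enal) | CC(=C)C=O | starting material
3 | (2E)-5-hydroxy-2-methylpent-2-enal | OCC/C=C(\C)C=O | intermediate
4 | 2-(triphenylphosphoranylidene)propanal | CC(C=O)=P(c1ccccc1)(c1ccccc1)c1ccccc1 | starting material
5 | (2E,4E)-7-hydroxy-2,4-dimethylhepta-2,4-dienal | OCC/C=C(C)/C=C(\C)C=O | intermediate
6 | 2-(triphenylphosphoranylidene)butanal | CCC(C=O)=P(c1ccccc1)(c1ccccc1)c1ccccc1 | starting material
7 | (2E,4E,6E)-2-ethyl-9-hydroxy-4,6-dimethylnona-2,4,6-trienal | OCC/C=C(C)/C=C(C)/C=C(\CC)C=O | intermediate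
8 | diethyl benzylphosphonate | CCOP(=O)(Cc1ccccc1)OCC | starting material
9 | (3E,5E,7E,9E)-8-ethyl-4,6-dimethyl-10-phenyldeca-3,5,7,9-tetraen-1-ol | OCC/C=C(C)/C=C(C)/C=C(CC)/C=C/c1ccccc1 | intermediate
10 | (3E,5E,7E,9E)-8-ethyl-4,6-dimethyl-10-phenyldeca-3,5,7,9-tetraenal | O=CC/C=C(C)/C=C(C)/C=C(CC)/C=C/c1ccccc1 | intermediate
11 | (2E)-2-ethylhex-2-enal | CCC/C=C(\CC)C=O | starting material
12 | triethyl{[(1E,3E)-2-ethylhexa-1,3-dien-1-yl]oxy}silane | CC/C=C/C(CC)=C/O[Si](CC)(CC)CC | intermediate
13 | (2E,7E,9E,11E,13E)-2,4,12-triethyl-8,10-dimethyl-14-phenyl-5-[(triethylsilyl)oxy]tetradeca-2,7,9,11,13-pentaenal, mixture of the four C4/C5 stereoisomers | O=C/C(CC)=C/C(CC)C(O[Si](CC)(CC)CC)C/C=C(C)/C=C(C)/C=C(CC)/C=C/c1ccccc1 | intermediate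
14 | iminium ion of 13 with the cinchona amine (configuration of the amine not encoded in the SMILES of 14–16), C4 epimer that cyclises (C4 as in 22, C5 either) | [NH+](=C/C(CC)=C/[C@H](CC)C(O[Si](CC)(CC)CC)C/C=C(C)/C=C(C)/C=C(CC)/C=C/c1ccccc1)C(c1ccnc2ccc(OC)cc12)C1CC2CCN1CC2C=C | intermediate (not isolated)
15 | dienamine tautomer of 14 (C4 trigonal, enamine double-bond geometries not fixed) | N(C=C(CC)C=C(CC)C(O[Si](CC)(CC)CC)C/C=C(C)/C=C(C)/C=C(CC)/C=C/c1ccccc1)C(c1ccnc2ccc(OC)cc12)C1CC2CCN1CC2C=C | intermediate (not isolated)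
16 | iminium ion of cycloadduct 17 with the catalyst amine | CCC(/C=C/c1ccccc1)=C\[C@@]1(C)C=C(C)[C@@H]2[C@H]([C@H](CC)C(O[Si](CC)(CC)CC)C2)[C@@]1(CC)C=[NH+]C(c1ccnc2ccc(OC)cc12)C1CC2CCN1CC2C=C | intermediate (not isolated)
17 | 3,4-diethyl-5-[(1E,3E)-2-ethyl-4-phenylbuta-1,3-dien-1-yl]-5,7-dimethyl-2-[(triethylsilyl)oxy]-2,3,3a,4,5,7a-hexahydro-1H-indene-4-carbaldehyde, trans-fused, ring centres as in 22, both epimers at the silyloxy carbon | CCC(/C=C/c1ccccc1)=C\[C@@]1(C)C=C(C)[C@@H]2[C@H]([C@H](CC)C(O[Si](CC)(CC)CC)C2)[C@@]1(CC)C=O | intermediate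
18 | the corresponding 4-carboxylic acid of 17, both epimers at the silyloxy carbon | CCC(/C=C/c1ccccc1)=C\[C@@]1(C)C=C(C)[C@@H]2[C@H]([C@H](CC)C(O[Si](CC)(CC)CC)C2)[C@@]1(CC)C(=O)O | intermediate
19 | 3,4-diethyl-5-[(1E,3E)-2-ethyl-4-phenylbuta-1,3-dien-1-yl]-2-hydroxy-5,7-dimethyl-2,3,3a,4,5,7a-hexahydro-1H-indene-4-carboxylic acid, both carbinol epimers | CCC(/C=C/c1ccccc1)=C\[C@@]1(C)C=C(C)[C@@H]2[C@H]([C@H](CC)C(O)C2)[C@@]1(CC)C(=O)O | intermediate (not isolated)
20 | (3S,3aR,4R,5R,7aS)-3,4-diethyl-5-[(1E,3E)-2-ethyl-4-phenylbuta-1,3-dien-1-yl]-5,7-dimethyl-2-oxo-2,3,3a,4,5,7a-hexahydro-1H-indene-4-carboxylic acid | CCC(/C=C/c1ccccc1)=C\[C@@]1(C)C=C(C)[C@@H]2[C@H]([C@H](CC)C(=O)C2)[C@@]1(CC)C(=O)O | intermediate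
21 | dilithium salt of 20 (carboxylate and C5–C6 enolate) | CCC(/C=C/c1ccccc1)=C\[C@@]1(C)C=C(C)[C@@H]2[C@H]([C@H](CC)C([O-])=C2)[C@@]1(CC)C(=O)[O-].[Li+].[Li+] | intermediate (not isolated)
22 | (1S,3S,3aR,4R,5R,7aR)-3,4-diethyl-5-[(1E,3E)-2-ethyl-4-phenylbuta-1,3-dien-1-yl]-1,5,7-trimethyl-2-oxo-2,3,3a,4,5,7a-hexahydro-1H-indene-4-carboxylic acid | CCC(/C=C/c1ccccc1)=C\[C@@]1(C)C=C(C)[C@@H]2[C@H]([C@H](CC)C(=O)[C@H]2C)[C@@]1(CC)C(=O)O | target

**Step count and risks**
Total: 11 steps. Longest linear sequence: 10 steps (steps 1–5 and 7–11); step 6 is the one-step side branch.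

The three steps most likely to fail:

Step 8 (the proposed new IMDA). The iminium ion of a hindered α-branched enal may form slowly or with poor geometry control, the diene terminus is fully substituted, and the ee depends on C4 epimerising faster than ring closure.

Step 7 (vinylogous aldol with silyl transfer). Aldehyde 10 can slip into conjugation or decompose under the Lewis acid, and α-attack or incomplete silyl transfer would lower the yield. The fallback uses the more nucleophilic ester-derived dienolate and adjusts the oxidation state afterwards. It sets out from 10: commercial ethyl (2E)-2-ethylhex-2-enoate (CCC/C=C(\CC)C(=O)OCC) is converted with lithium diisopropylamide and t-BuMe2SiCl into tert-butyl{[(3E)-1-ethoxy-2-ethylhexa-1,3-dien-1-yl]oxy}dimethylsilane F1. F1 adds to 10 through its γ-carbon with BF3·OEt2 at −78 °C to give ethyl (2E,7E,9E,11E,13E)-2,4,12-triethyl-5-hydroxy-8,10-dimethyl-14-phenyltetradeca-2,7,9,11,13-pentaenoate F2. Et3SiCl and imidazole give the silyl ether ester F3, diisobutylaluminium hydride gives (2E,7E,9E,11E,13E)-2,4,12-triethyl-8,10-dimethyl-14-phenyl-5-[(triethylsilyl)oxy]tetradeca-2,7,9,11,13-pentaen-1-ol F4, and MnO2 oxidises the allylic alcohol. The fallback comes back to the route at 13.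

Step 11 (C6 methylation). The carboxylate may steer the base towards C4, and double methylation or proton exchange can erode the yield. The fallback builds the methyl group by methylenation and conjugate reduction, which can only happen at the C6 methylene. It sets out from 20: N-methylanilinium trifluoroacetate and paraformaldehyde in THF at reflux give 3,4-diethyl-5-[(1E,3E)-2-ethyl-4-phenylbuta-1,3-dien-1-yl]-5,7-dimethyl-1-methylidene-2-oxo-2,3,3a,4,5,7a-hexahydro-1H-indene-4-carboxylic acid F5. Conjugate reduction of F5 with KBH(s-Bu)3 (2.2 equiv, THF, −78 °C) and protonation of the enolate, with base equilibration (DBU) if needed, gives the methyl group in its stable configuration. The fallback comes back to the route at 22.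

**Further compounds**
F1 | step 7 | tert-butyl{[(3E)-1-ethoxy-2-ethylhexa-1,3-dien-1-yl]oxy}dimethylsilane | CC/C=C/C(CC)=C(OCC)O[Si](C)(C)C(C)(C)C
F2 | step 7 | ethyl (2E,7E,9E,11E,13E)-2,4,12-triethyl-5-hydroxy-8,10-dimethyl-14-phenyltetradeca-2,7,9,11,13-pentaenoate (C4/C5 stereoisomer mixture) | CCOC(=O)/C(CC)=C/C(CC)C(O)C/C=C(C)/C=C(C)/C=C(CC)/C=C/c1ccccc1
F3 | step 7 | ethyl (2E,7E,9E,11E,13E)-2,4,12-triethyl-8,10-dimethyl-14-phenyl-5-[(triethylsilyl)oxy]tetradeca-2,7,9,11,13-pentaenoate (C4/C5 stereoisomer mixture) | CCOC(=O)/C(CC)=C/C(CC)C(O[Si](CC)(CC)CC)C/C=C(C)/C=C(C)/C=C(CC)/C=C/c1ccccc1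
F4 | step 7 | (2E,7E,9E,11E,13E)-2,4,12-triethyl-8,10-dimethyl-14-phenyl-5-[(triethylsilyl)oxy]tetradeca-2,7,9,11,13-pentaen-1-ol (C4/C5 stereoisomer mixture) | OC/C(CC)=C/C(CC)C(O[Si](CC)(CC)CC)C/C=C(C)/C=C(C)/C=C(CC)/C=C/c1ccccc1
F5 | step 11 | 3,4-diethyl-5-[(1E,3E)-2-ethyl-4-phenylbuta-1,3-dien-1-yl]-5,7-dimethyl-1-methylidene-2-oxo-2,3,3a,4,5,7a-hexahydro-1H-indene-4-carboxylic acid (ring centres as in 20) | CCC(/C=C/c1ccccc1)=C\[C@@]1(C)C=C(C)[C@@H]2[C@H]([C@H](CC)C(=O)C2=C)[C@@]1(CC)C(=O)O
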